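**Plan** (ring D = the cyclohexene, numbered C1 (CMe), C2 (=CH), C3 (bears ring A, the resorcinol that also carries the flavanone), C4 (bears the ring-B aroyl group), C5 (bears resorcinol ring C), C6 (CH2))
- Retrosynthesis: cut the ring A–flavanone C2 bond (chromone arylation), then the ring-B aryl–carbonyl bond, which reveals a lactone between the C4 carboxyl carbon and the ortho-oxygen of ring C (a dihydrocoumarin), then C2–C3 and C6–C1 together, which removes propyne.
- Enabling feature: in that lactone C3 is the β-carbon of an exocyclic E-aryl enoate held s-cis, and C5 is a ring carbon whose CH2 arm (C6, as CH2ZnI) sits pseudoaxial over one enoate face, so nickel can stitch C3, propyne and C6 into ring D in one catalytic event.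
- Forward order: 4-(chloromethyl)coumarin (ring C plus lactone) → C5 by asymmetric conjugate reduction → enoate by aldol condensation with the ring-A aldehyde → ring D by nickel annulation with propyne → lactone opened by the ring-B Grignard reagent → chromanone rings joined by rhodium-catalysed chromone arylation → desilylation.
- Stereochemistry: C5 from the chiral copper hydride catalyst; C3 relayed from C5 in the key step; C4 by thermodynamic equilibration (all-equatorial); flavanone C2 from the chiral rhodium catalyst.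

Key step: step 6

Assumption: the chiral ligands in steps 2 and 11 are taken to induce 4S and 2R as drawn; the antipodal ligand is used if the sense proves opposite. TBS = tert-butyldimethylsilyl.

**Step 1**
Reactants: 1 4-(chloromethyl)-7-hydroxy-2H-chromen-2-one
Product: 2 4-(chloromethyl)-7-(TBS-oxy)-2H-chromen-2-one
Conditions: TBSOTf, 2,6-lutidine, CH2Cl2, 0 °C
Reagents that add atoms: tert-butyldimethylsilyl trifluoromethanesulfonate, CC(C)(C)[Si](C)(C)OS(=O)(=O)C(F)(F)F
Why: O-silylation of the phenol with a silyl triflate and a hindered pyridine base should leave untouched the reactive allylic chloride, which imidazole or a trialkylamine could alkylate.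

**Step 2**
Reactants: 2 4-(chloromethyl)-7-(TBS-oxy)-2H-chromen-2-one
Product: 3 (4S)-4-(chloromethyl)-7-(TBS-oxy)-3,4-dihydro-2H-chromen-2-one
Conditions: Cu(OAc)2·H2O (3 mol %), (R)-DTBM-SEGPHOS (3.3 mol %), (EtO)2MeSiH, t-BuOH, toluene, 0 → 25 °C
Reagents that add atoms: none
Why: Ligand-controlled asymmetric copper hydride conjugate reduction of the β,β-disubstituted unsaturated lactone should deliver hydride to lactone C4 on one face, which sets the future C5 of ring D, and t-BuOH should protonate the copper enolate before it can displace the γ-chloride.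

**Step 3**
Reactants: 4 5-chloro-2,4-dihydroxybenzaldehyde
Product: 5 5-chloro-2,4-bis(TBS-oxy)benzaldehyde
Conditions: TBSCl, imidazole, DMF, 25 °C
Reagents that add atoms: tert-butyldimethylsilyl chloride, CC(C)(C)[Si](C)(C)Cl
Why: Standard O-silylation of both phenols with a silyl chloride and imidazole.

**Step 4**
Reactants: 3 (4S)-4-(chloromethyl)-7-(TBS-oxy)-3,4-dihydro-2H-chromen-2-one; 5 5-chloro-2,4-bis(TBS-oxy)benzaldehyde
Product: 8 (3E,4R)-3-{[5-chloro-2,4-bis(TBS-oxy)phenyl]methylidene}-4-(chloromethyl)-7-(TBS-oxy)-3,4-dihydro-2H-chromen-2-one, via lithium aldolate 6 (not isolated), via mesylate 7 (not isolated)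
Conditions: LiN(iPr)2, THF, −78 °C; 5; then MsCl, Et3N, −78 → 0 °C
Reagents that add atoms: none
Why: Aldol addition of the lithium lactone enolate to the non-enolizable aldehyde at −78 °C, O-mesylation and loss of the labile electron-rich benzylic mesylate make up an aldol condensation that should give the conjugated E-arylidene lactone (the thermodynamic geometry) without touching the stereocentre at lactone C4.

**Step 5**
Reactants: 8 (3E,4R)-arylidene lactone chloride
Product: 9 (3E,4R)-3-{[5-chloro-2,4-bis(TBS-oxy)phenyl]methylidene}-4-(iodomethyl)-7-(TBS-oxy)-3,4-dihydro-2H-chromen-2-one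
Conditions: NaI, 2-butanone, 80 °C
Reagents that add atoms: sodium iodide, [Na+].[I-]
Why: Finkelstein exchange (SN2 at the primary carbon) should give the iodide that zinc can insert into.

**Step 6**
Reactants: 9 (3E,4R)-arylidene lactone iodide; 10 propyne
Product: 13 (6aR,7R,10aS)-7-[5-chloro-2,4-bis(TBS-oxy)phenyl]-9-methyl-3-(TBS-oxy)-6a,7,10,10a-tetrahydro-6H-benzo[c]chromen-6-one (trans-fused), via alkylzinc iodide 11 (not isolated), via zinc enolate 12 (not isolated)
Conditions: Zn dust, LiCl, THF, 35 °C; then Ni(cod)2 (10 mol %), propyne (5 equiv), THF, 0 → 25 °C; aq NH4Cl; then DBU (10 mol %), CH2Cl2, 25 °C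
Reagents that add atoms: none
Why: Proposed new method: zerovalent nickel should bind the s-cis exocyclic aryl enoate of 11 and propyne and couple them oxidatively, joining C3 (the enoate β-carbon) to the unsubstituted alkyne carbon (C2) and leaving divalent nickel on the methyl-bearing carbon (C1) and the enolate oxygen, after which the tethered C6–ZnI arm transmetalates within the same molecule and C(sp2)–C(sp3) reductive elimination forms C1–C6, giving zinc enolate 12 and returning zerovalent nickel. The closest known reaction type is the nickel-catalysed three-component alkylative coupling of an enone, an alkyne and an organozinc reagent, known with an external organozinc or with the alkyne tied to the enone, but not with the zinc arm tied to the enoate so that a carbocycle closes. Ring D thus closes as a formal [4+2] annulation of the C3–C4–C5–C6 unit with the two alkyne carbons, the ring-closing event being reductive elimination from a seven-membered nickelacycle to the six-membered ring, and syn addition across the alkyne gives the cis alkene that the ring needs. C3 is set under control of C5: allylic strain with the E-aryl group holds the CH2ZnI arm on C5 pseudoaxial over one enoate face, nickel and propyne add to the other face, and this gives the 3,5-cis relation of rings A and C; C4 is set when 12 is protonated and is equilibrated by DBU toward the trans ring fusion (it is equilibrated again in step 8). The step needs three selectivities: bond formation at the terminal alkyne carbon (steric preference, nickel ends next to the methyl group), alkyl transfer in place of β-hydride elimination or direct nickel-catalysed conjugate addition of the organozinc (phosphine-free catalyst, excess propyne, intramolecular transmetalation), and no migration of the exocyclic alkene into the lactone ring (neutral medium, low temperature).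

**Step 7**
Reactants: 14 4-bromobenzene-1,3-diol
Product: 15 1-bromo-2,4-bis(TBS-oxy)benzene
Conditions: TBSCl, imidazole, DMF, 25 °C
Reagents that add atoms: tert-butyldimethylsilyl chloride, CC(C)(C)[Si](C)(C)Cl
Why: Standard O-silylation of both phenols with a silyl chloride and imidazole.

**Step 8**
Reactants: 13 trans-fused tricyclic lactone; 15 1-bromo-2,4-bis(TBS-oxy)benzene
Product: 17 [(1R,2R,6S)-2-[5-chloro-2,4-bis(TBS-oxy)phenyl]-6-[2-hydroxy-4-(TBS-oxy)phenyl]-4-methylcyclohex-3-en-1-yl][2,4-bis(TBS-oxy)phenyl]methanone, via aryl Grignard reagent 16 (not isolated)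
Conditions: 15, Mg turnings, LiCl, THF, 25 °C; then 13, −40 → 0 °C; aq NH4Cl; then DBU (20 mol %), CH2Cl2, 25 °C
Reagents that add atoms: none
Why: Acyl substitution of the aryl lactone by the aryl Grignard reagent should stop at the ketone because the ring-C phenoxide leaves and the crowded, enolizable product resists a second addition, and DBU then equilibrates C4 of ring D, now alpha to the ketone, to the all-equatorial 3,4-trans-4,5-trans arrangement.

**Step 9**
Reactants: 17 ring-A chloro ketone
Product: 18 [(1R,2R,6S)-2-[2,4-bis(TBS-oxy)-5-(4,4,5,5-tetramethyl-1,3,2-dioxaborolan-2-yl)phenyl]-6-[2-hydroxy-4-(TBS-oxy)phenyl]-4-methylcyclohex-3-en-1-yl][2,4-bis(TBS-oxy)phenyl]methanone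
Conditions: B2pin2, Pd2(dba)3 (2 mol %), XPhos (8 mol %), KOAc, dioxane, 100 °C
Reagents that add atoms: bis(pinacolato)diboron, CC1(C)OB(OC1(C)C)B1OC(C)(C)C(C)(C)O1
Why: Miyaura borylation of the aryl chloride with a zerovalent palladium catalyst carrying the bulky electron-rich XPhos ligand should tolerate the ketone, the free phenol and the alkene.

**Step 10**
Reactants: 19 7-hydroxy-4H-chromen-4-one
Product: 20 7-(TBS-oxy)-4H-chromen-4-one
Conditions: TBSCl, imidazole, DMF, 25 °C
Reagents that add atoms: tert-butyldimethylsilyl chloride, CC(C)(C)[Si](C)(C)Cl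
Why: Standard O-silylation of the phenol with a silyl chloride and imidazole.

**Step 11**
Reactants: 18 ring-A pinacol boronate; 20 7-(TBS-oxy)-4H-chromen-4-one
Product: 21 hexa-O-TBS ether of the target (ring-C ortho-hydroxyl free; flavanone 2R; ring D as in the target)
Conditions: [RhCl(C2H4)2]2 (3 mol %), (R,R)-Ph-bod (chiral diene, 6.6 mol %), KOH (20 mol %), dioxane/H2O 10:1, 50 °C
Reagents that add atoms: none
Why: Rhodium-catalysed asymmetric 1,4-addition of the aryl boronate to the chromone (Hayashi–Miyaura reaction) should form the C2–aryl bond of the flavanone, with the chiral diene ligand alone fixing the 2R configuration, independent of the remote ring-D stereocentres.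

**Step 12**
Reactants: 21 hexa-O-TBS ether of the target
Product: 22 (2R)-2-{5-[(1R,5S,6R)-6-(2,4-dihydroxybenzoyl)-5-(2,4-dihydroxyphenyl)-3-methylcyclohex-2-en-1-yl]-2,4-dihydroxyphenyl}-7-hydroxy-2,3-dihydro-4H-chromen-4-one
Conditions: HF·pyridine, pyridine, THF, 0 → 25 °C
Reagents that add atoms: none
Why: Fluoride-mediated cleavage of the six aryl silyl ethers under buffered, weakly acidic conditions should free the phenols without base (which would open the flavanone and epimerize C2) and without strong acid (which could add the ring-A phenol to the ring-D alkene).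

**Compound list**
1 | 4-(chloromethyl)-7-hydroxy-2H-chromen-2-one | O=c1cc(CCl)c2ccc(O)cc2o1 | starting material
2 | 4-(chloromethyl)-7-(TBS-oxy)-2H-chromen-2-one | O=c1cc(CCl)c2ccc(O[Si](C)(C)C(C)(C)C)cc2o1 | intermediate
3 | (4S)-4-(chloromethyl)-7-(TBS-oxy)-3,4-dihydro-2H-chromen-2-one | O=C1C[C@H](CCl)c2ccc(O[Si](C)(C)C(C)(C)C)cc2O1 | intermediate
4 | 5-chloro-2,4-dihydroxybenzaldehyde | O=Cc1cc(Cl)c(O)cc1O | starting material
5 | 5-chloro-2,4-bis(TBS-oxy)benzaldehyde | O=Cc1cc(Cl)c(O[Si](C)(C)C(C)(C)C)cc1O[Si](C)(C)C(C)(C)C | intermediate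
6 | lithium aldolate of 3 and 5 (3,4-trans lactone; both carbinol epimers; not isolated) | [Li]OC(c3cc(Cl)c(O[Si](C)(C)C(C)(C)C)cc3O[Si](C)(C)C(C)(C)C)[C@@H]1C(=O)Oc2cc(O[Si](C)(C)C(C)(C)C)ccc2[C@H]1CCl | intermediate
7 | methanesulfonate of the aldol (3,4-trans lactone; both epimers; not isolated) | CS(=O)(=O)OC(c3cc(Cl)c(O[Si](C)(C)C(C)(C)C)cc3O[Si](C)(C)C(C)(C)C)[C@@H]1C(=O)Oc2cc(O[Si](C)(C)C(C)(C)C)ccc2[C@H]1CCl | intermediate
8 | (3E,4R)-3-{[5-chloro-2,4-bis(TBS-oxy)phenyl]methylidene}-4-(chloromethyl)-7-(TBS-oxy)-3,4-dihydro-2H-chromen-2-one | O=C1Oc2cc(O[Si](C)(C)C(C)(C)C)ccc2[C@@H](CCl)/C1=C\c3cc(Cl)c(O[Si](C)(C)C(C)(C)C)cc3O[Si](C)(C)C(C)(C)C | intermediate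
9 | (3E,4R)-3-{[5-chloro-2,4-bis(TBS-oxy)phenyl]methylidene}-4-(iodomethyl)-7-(TBS-oxy)-3,4-dihydro-2H-chromen-2-one | O=C1Oc2cc(O[Si](C)(C)C(C)(C)C)ccc2[C@@H](CI)/C1=C\c3cc(Cl)c(O[Si](C)(C)C(C)(C)C)cc3O[Si](C)(C)C(C)(C)C | intermediate
10 | propyne | CC#C | starting material
11 | alkylzinc iodide from 9 (C–I replaced by C–ZnI; not isolated) | O=C1Oc2cc(O[Si](C)(C)C(C)(C)C)ccc2[C@@H](C[Zn]I)/C1=C\c3cc(Cl)c(O[Si](C)(C)C(C)(C)C)cc3O[Si](C)(C)C(C)(C)C | intermediate
12 | zinc enolate of tricyclic lactone 13 (not isolated) | CC1=C[C@@H](c2cc(Cl)c(O[Si](C)(C)C(C)(C)C)cc2O[Si](C)(C)C(C)(C)C)C2=C(O[Zn]I)Oc3cc(O[Si](C)(C)C(C)(C)C)ccc3[C@H]2C1 | intermediate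
13 | (6aR,7R,10aS)-7-[5-chloro-2,4-bis(TBS-oxy)phenyl]-9-methyl-3-(TBS-oxy)-6a,7,10,10a-tetrahydro-6H-benzo[c]chromen-6-one (trans-fused; 7-aryl trans to C6) | CC1=C[C@@H](c2cc(Cl)c(O[Si](C)(C)C(C)(C)C)cc2O[Si](C)(C)C(C)(C)C)[C@@H]2C(=O)Oc3cc(O[Si](C)(C)C(C)(C)C)ccc3[C@H]2C1 | intermediate
14 | 4-bromobenzene-1,3-diol | Oc1ccc(Br)c(O)c1 | starting material
15 | 1-bromo-2,4-bis(TBS-oxy)benzene | CC(C)(C)[Si](C)(C)Oc1ccc(Br)c(O[Si](C)(C)C(C)(C)C)c1 | intermediate
16 | [2,4-bis(TBS-oxy)phenyl]magnesium bromide (not isolated) | CC(C)(C)[Si](C)(C)Oc1ccc([Mg]Br)c(O[Si](C)(C)C(C)(C)C)c1 | intermediate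
17 | [(1R,2R,6S)-2-[5-chloro-2,4-bis(TBS-oxy)phenyl]-6-[2-hydroxy-4-(TBS-oxy)phenyl]-4-methylcyclohex-3-en-1-yl][2,4-bis(TBS-oxy)phenyl]methanone (all-trans) | CC1=C[C@@H](c2cc(Cl)c(O[Si](C)(C)C(C)(C)C)cc2O[Si](C)(C)C(C)(C)C)[C@H](C(=O)c2ccc(O[Si](C)(C)C(C)(C)C)cc2O[Si](C)(C)C(C)(C)C)[C@@H](c2ccc(O[Si](C)(C)C(C)(C)C)cc2O)C1 | intermediate
18 | pinacol boronate of 17 (Bpin in place of the ring-A chlorine) | CC1=C[C@@H](c2cc(B3OC(C)(C)C(C)(C)O3)c(O[Si](C)(C)C(C)(C)C)cc2O[Si](C)(C)C(C)(C)C)[C@H](C(=O)c2ccc(O[Si](C)(C)C(C)(C)C)cc2O[Si](C)(C)C(C)(C)C)[C@@H](c2ccc(O[Si](C)(C)C(C)(C)C)cc2O)C1 | intermediate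
19 | 7-hydroxy-4H-chromen-4-one | O=c1ccoc2cc(O)ccc12 | starting material
20 | 7-(TBS-oxy)-4H-chromen-4-one | O=c1ccoc2cc(O[Si](C)(C)C(C)(C)C)ccc12 | intermediate
21 | hexa-O-TBS ether of the target (ring-C ortho-hydroxyl free; flavanone 2R; ring D 1R,5S,6R as in 22) | CC1=C[C@@H](c2cc([C@H]3CC(=O)c4ccc(O[Si](C)(C)C(C)(C)C)cc4O3)c(O[Si](C)(C)C(C)(C)C)cc2O[Si](C)(C)C(C)(C)C)[C@H](C(=O)c2ccc(O[Si](C)(C)C(C)(C)C)cc2O[Si](C)(C)C(C)(C)C)[C@@H](c2ccc(O[Si](C)(C)C(C)(C)C)cc2O)C1 | intermediate
22 | (2R)-2-{5-[(1R,5S,6R)-6-(2,4-dihydroxybenzoyl)-5-(2,4-dihydroxyphenyl)-3-methylcyclohex-2-en-1-yl]-2,4-dihydroxyphenyl}-7-hydroxy-2,3-dihydro-4H-chromen-4-one | CC1=C[C@@H](c2cc([C@H]3CC(=O)c4ccc(O)cc4O3)c(O)cc2O)[C@H](C(=O)c2ccc(O)cc2O)[C@@H](c2ccc(O)cc2O)C1 | target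

**Totals**
Total step count: 12. Longest linear sequence: 9 steps (1, 2, 4, 5, 6, 8, 9, 11, 12).

**Steps most likely to fail**

Step 6 (proposed new method). The oxidative coupling may be outrun by nickel-catalysed conjugate addition of the alkylzinc to a second enoate, by β-hydride elimination after transmetalation, by oligomerization of propyne, by migration of the exocyclic alkene into the lactone ring, or by addition to the wrong enoate face. Fallback with known chemistry, from iodide 9 to lactone 13: the alkylzinc 11 is made as in step 6 and coupled with 2-bromopropene (Pd(PPh3)4, THF, 50 °C; Negishi coupling) to give the 2-methylallyl arylidene lactone F1. Vinylmagnesium bromide with CuI and TMSCl (THF, −78 °C) should then add a vinyl group to C3 from the face opposite the pseudoaxial arm on C5, and protonation with DBU equilibration should give the trans lactone diene F2. Ring-closing metathesis with second-generation Grubbs catalyst (CH2Cl2, 40 °C) closes ring D at C1=C2 and the route comes back at 13.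

Step 11. The hindered, electron-rich boronate may protodeboronate under aqueous base, the chromone may convert slowly, or catalyst control at flavanone C2 may be insufficient. Fallback, from boronate 18 and chromone 20 to 21: the same 1,4-addition is run without a chiral ligand ([Rh(OH)(cod)]2, dioxane/H2O, 50 °C), which should give 21 together with its C2 epimer, the (2S)-flavanone F4. The two are diastereomers and are separated by chromatography. F4 is returned to the epimer mixture with DBU (retro-oxa-Michael opening to the 2′-hydroxychalcone and reclosure) and recycled, so the route comes back at 21.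

Step 8. The Grignard reagent may add twice to the lactone carbonyl, or enolize the lactone in place of adding. Fallback, from lactone 13 to ketone 17: aminolysis with Me(MeO)NH·HCl and i-PrMgCl (THF, −20 °C) opens the lactone to the phenolic N-methoxy-N-methylamide F3. Its chelated tetrahedral adduct with excess Grignard reagent 16 (made from 15 as before, 0 °C) cannot collapse before work-up (Weinreb ketone synthesis), and DBU equilibration as in step 8 returns the route at 17.

**Further compounds**
F1 | step 6 | (3E,4R)-3-{[5-chloro-2,4-bis(TBS-oxy)phenyl]methylidene}-4-(2-methylprop-2-en-1-yl)-7-(TBS-oxy)-3,4-dihydro-2H-chromen-2-one | O=C1Oc2cc(O[Si](C)(C)C(C)(C)C)ccc2[C@@H](CC(C)=C)/C1=C\c3cc(Cl)c(O[Si](C)(C)C(C)(C)C)cc3O[Si](C)(C)C(C)(C)C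
F2 | step 6 | 3,4-trans lactone diene: 3-{1-[5-chloro-2,4-bis(TBS-oxy)phenyl]prop-2-en-1-yl}-4-(2-methylprop-2-en-1-yl)-7-(TBS-oxy)-3,4-dihydro-2H-chromen-2-one (stereocentres as in 13) | C=C[C@@H](c3cc(Cl)c(O[Si](C)(C)C(C)(C)C)cc3O[Si](C)(C)C(C)(C)C)[C@@H]1C(=O)Oc2cc(O[Si](C)(C)C(C)(C)C)ccc2[C@H]1CC(C)=C
F3 | step 8 | (1R,2R,6S)-2-[5-chloro-2,4-bis(TBS-oxy)phenyl]-6-[2-hydroxy-4-(TBS-oxy)phenyl]-N-methoxy-N,4-dimethylcyclohex-3-ene-1-carboxamide | CC1=C[C@@H](c2cc(Cl)c(O[Si](C)(C)C(C)(C)C)cc2O[Si](C)(C)C(C)(C)C)[C@H](C(=O)N(C)OC)[C@@H](c2ccc(O[Si](C)(C)C(C)(C)C)cc2O)C1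
F4 | step 11 | (2S)-flavanone epimer of 21 | CC1=C[C@@H](c2cc([C@@H]3CC(=O)c4ccc(O[Si](C)(C)C(C)(C)C)cc4O3)c(O[Si](C)(C)C(C)(C)C)cc2O[Si](C)(C)C(C)(C)C)[C@H](C(=O)c2ccc(O[Si](C)(C)C(C)(C)C)cc2O[Si](C)(C)C(C)(C)C)[C@@H](c2ccc(O[Si](C)(C)C(C)(C)C)cc2O)C1
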